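(All constants come from no measurement; the rest is arithmetic.)

If [incoming ligand] is to stay close to its saturation value, its first-order loss divided by its transfer coefficient has to be small against one, so I reckoned that ratio first for the flask below.

starting complex 0.20 M; scavenger 1.50 equiv; gas 32 mM (held); time 20 min

    starting complex + incoming ligand ⇌ leaving ligand + complex with one exchanged (K1 = 3.1, k1 = 1.2 L mol⁻¹ min⁻¹)
    complex with one exchanged + incoming ligand ⇌ leaving ligand + complex with two exchanged (K2 = 7.4, k2 = 2.7 L mol⁻¹ min⁻¹)
    complex with two exchanged + incoming ligand ⇌ leaving ligand + complex with three exchanged (K3 = 220, k3 = 5.9 L mol⁻¹ min⁻¹)
    leaving ligand + incoming ligand ⇌ idle adduct, settled at all times (K4 = 32 L mol⁻¹)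
    scavenger + leaving ligand → scavenged by-product (k5 = 28 L mol⁻¹ min⁻¹)
    gas ⇌ incoming ligand, rate k6*(csat - [incoming ligand]) (k6 = 0.22 min⁻¹, csat = 32 mM)

- part of the starting complex that has reacted at 20 min
- share of the unused incoming ligand that is free and not bound as idle adduct, at 20 min

- for leaving ligand the idle adduct is counted in
- at the start none of incoming ligand is dissolved
- run time (flask): 20 min

At the charge, the first exchange removed dissolved ligand with a pseudo-first-order constant of 0.240 min⁻¹, while transfer refilled it with 0.22 min⁻¹. The demand ratio, the summed first-order loss to the complexes present divided by the transfer coefficient, therefore began at 1.09, with loss and refilling about level, so this flask stood far from the saturated case. With [incoming ligand] at 32 mM from the first moment, the first exchange gives 53.6% reacted by 20 min. The other end of my reckoning was the plateau, where transfer into the gap balances the loss and [incoming ligand] equals saturation divided by one plus the ratio, 15.3 mM. The rise to it has a relaxation time of 2.17 min, shorter than the run, so I joined the ends by letting the starting complex decay at the plateau for the run minus that lag. This gave 27.9%. I expected that to run high, since the second exchange has a larger rate constant than the first and adds to the loss once its complex forms.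

The forecast gave 25.5% reacted, lower than my figure, and 97.9% free, and it called the run “limited by gas transfer”, where my ratio put transfer and uptake about level.

The flask gave 26.0% reacted and 97.9% free. In this flask, half of the turnover of uptake up to 20 min was done by 9.48 min, and half of that of the first exchange by 9.99 min. The scavenger took up leaving ligand meanwhile, and 76.2% of it was still free at 20.0 min. By then the demand ratio of the flask, counting all three exchanges, stood at 1.51, up from 1.09, which reckons to 12.7 mM against 12.9 mM found. The neighbour flask with 0.380 equiv of scavenger began at the same 1.09, and at 20.0 min its ratio of 1.50 reckons to 12.8 mM against 12.7 mM found, with 25.5% reacted.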